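**Plan**

1. Labdane numbering is used: ring A is C1–C5 and C10, ring B is C5–C10, C17 sits on C8, C20 on C10, and the side chain is C11–C16. The retrosynthesis first cuts the C11–C12 bond (as a C11=C12 Wittig alkene) and returns the 7-en-17-oic acid to a 6-ene that carries C17 as CH2OSi.
2. The bicycle is then cut at C5–C10 and C8–C9. The C9(H)–C10(CH3) edge of ring B, with C11 as a formyl group, is an (E)-3-methyl-2-enal; C5–C8 is a 1,3-diene; C1–C4 of ring A is the tether between them.
3. Forward: an acyclic trienal is built (nitrile alkylation, vinylogous olefination, Zr-catalysed methylalumination), rings A and B arise together in one intramolecular Diels–Alder reaction, and the C12–C16 chain is then joined at C11.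
4. End game: C17 is oxidised, the ring alkene is moved from C6=C7 into conjugation (C7=C8), and C11=C12 is saturated.
5. Stereochemistry: C5, C9 and C10 (and the transient C8) come from the catalyst-controlled endo cycloaddition of an (E)-enal onto an (E,E)-diene; C13 comes from (R)-2-methylsuccinic acid 4-methyl ester.

Key step: step 8

Remark: which antipode of the oxazaborolidinium cation leaves the required enal face open cannot be asserted for a β,β-disubstituted enal; the catalyst is defined as the enantiomer that proves to give the drawn adduct.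

**Route**

Step 1
Reactants: 1 isobutyronitrile; 2 5-iodopent-1-yne
Product: 4 2,2-dimethylhept-6-ynenitrile, via lithiated isobutyronitrile 3 (not isolated)
Conditions: LiN(i-Pr)2, THF, −78 °C; then 2, −78 °C → rt
Reagents that add atoms: none
Why: Nitrile anion alkylation: the compact α-cyano carbanion should displace the primary iodide faster than it deprotonates the alkyne, creating the C4 quaternary carbon with its gem-dimethyl pair.

Step 2
Reactants: 4 2,2-dimethylhept-6-ynenitrile
Product: 6 2,2-dimethylhept-6-ynal, via N-diisobutylalumanyl aldimine 5 (not isolated)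
Conditions: i-Bu2AlH (1.2 equiv), CH2Cl2, −78 → −40 °C; then 1 M HCl, 0 °C
Reagents that add atoms: water, O
Why: Nitrile-to-aldehyde reduction: hydride addition stops at the N-aluminated imine, which aqueous acid hydrolyses, so over-reduction is excluded and the non-enolisable aldehyde (C5) is obtained directly.

Step 3
Reactants: 6 2,2-dimethylhept-6-ynal; 7 triethyl 4-phosphonocrotonate
Product: 9 ethyl (2E,4E)-6,6-dimethylundeca-2,4-dien-10-ynoate, via lithiated phosphonocrotonate 8 (not isolated)
Conditions: 7, LiN(SiMe3)2, THF, −78 °C; then 6, −78 → 0 °C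
Reagents that add atoms: none
Why: Vinylogous Horner–Wadsworth–Emmons olefination: the non-enolisable, α-quaternary aldehyde should give the new C5=C6 alkene with E geometry, while the C7=C8 alkene keeps the E geometry of the reagent.

Step 4
Reactants: 9 ethyl (2E,4E)-6,6-dimethylundeca-2,4-dien-10-ynoate
Product: 10 (2E,4E)-6,6-dimethylundeca-2,4-dien-10-yn-1-ol
Conditions: i-Bu2AlH (2.3 equiv), CH2Cl2, −78 °C; aq. KNaC4H4O6
Reagents that add atoms: none
Why: 1,2-Reduction of a conjugated ester with i-Bu2AlH should give the dienol (C17–OH) without touching the diene or the alkyne.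

Step 5
Reactants: 10 (2E,4E)-6,6-dimethylundeca-2,4-dien-10-yn-1-ol
Product: 11 tert-butyl{[(2E,4E)-6,6-dimethylundeca-2,4-dien-10-yn-1-yl]oxy}dimethylsilane
Conditions: TBSCl, imidazole, CH2Cl2, 0 °C → rt
Reagents that add atoms: tert-butyldimethylsilyl chloride, CC(C)(C)[Si](C)(C)Cl
Why: Standard silylation of a primary alcohol masks C17–OH so that only the alcohol made in step 6 is oxidised in step 7.

Step 6
Reactants: 11 tert-butyl{[(2E,4E)-6,6-dimethylundeca-2,4-dien-10-yn-1-yl]oxy}dimethylsilane
Product: 14 (2E,8E,10E)-12-[(tert-butyldimethylsilyl)oxy]-3,7,7-trimethyldodeca-2,8,10-trien-1-ol, via (E)-alkenyldimethylalane 12 (not isolated), via lithium alkenyl(butyl)dimethylalanate 13 (not isolated)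
Conditions: AlMe3 (2.5 equiv), Cp2ZrCl2 (25 mol%), CH2Cl2, 0 °C → rt; volatiles removed; n-BuLi, THF/hexane, −78 → 0 °C; (CH2O)n, rt; aq. KNaC4H4O6
Reagents that add atoms: trimethylaluminium, C[Al](C)C; paraformaldehyde (as formaldehyde), C=O
Why: Zirconium-catalysed carboalumination (Negishi methylalumination) adds CH3 and Al syn across the terminal alkyne only, and the derived alanate is hydroxymethylated with retention, so the C9=C10 alkene is formed E with C11 cis to the C10 methyl.

Step 7
Reactants: 14 (2E,8E,10E)-12-[(tert-butyldimethylsilyl)oxy]-3,7,7-trimethyldodeca-2,8,10-trien-1-ol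
Product: 15 (2E,8E,10E)-12-[(tert-butyldimethylsilyl)oxy]-3,7,7-trimethyldodeca-2,8,10-trienal
Conditions: MnO2 (excess), CH2Cl2, rt
Reagents that add atoms: none
Why: Allylic oxidation with MnO2 is neutral and should give the enal (C11) without E/Z isomerisation or loss of the silyl ether.

Step 8
Reactants: 15 (2E,8E,10E)-12-[(tert-butyldimethylsilyl)oxy]-3,7,7-trimethyldodeca-2,8,10-trienal
Product: 16 (1S,2S,4aS,8aS)-2-{[(tert-butyldimethylsilyl)oxy]methyl}-5,5,8a-trimethyl-1,2,4a,5,6,7,8,8a-octahydronaphthalene-1-carbaldehyde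
Conditions: 1-(2-methylphenyl)-3,3-diphenyltetrahydro-1H,3H-pyrrolo[1,2-c][1,3,2]oxazaborole (20 mol%, one enantiomer, of the sense that gives 16), HN(SO2CF3)2 (18 mol%), CH2Cl2, −78 → −20 °C
Reagents that add atoms: none
Why: Proposed new method: the chiral oxazaborolidinium cation binds the C11 formyl oxygen (with the usual formyl C–H···O contact) and lowers the enal LUMO, so the tethered 1,4-dialkyl diene should add suprafacially in a concerted, asynchronous [4+2] event that forms C5–C10 and C8–C9; the closest known reactions are oxazaborolidinium- and Me2AlCl-promoted type 1 intramolecular Diels–Alder reactions of deca-2,8,10-trienals and trienimides lacking the 3-methyl group, so the untested element is catalyst-controlled formation of the angular quaternary carbon. Ring B closes as the cyclohexene of the cycloaddition (new C6=C7 alkene) and ring A as the six-membered ring spanned by the C1–C4 tether, helped by the C4 gem-dimethyl group. C9 and C10 take their cis CHO/CH3 relationship from the (E)-enal, C5 and C8 their cis relationship from the (E,E)-diene, and the trans ring fusion (C20 anti to H-5) from the endo arrangement in which the bound carbonyl lies under the diene and the tether is exo in a chair; the absolute configuration (5S,10S) comes only from the enal face left open by the catalyst. The step needs endo over exo selectivity, one enal face and an unchanged enal geometry: Lewis-acid activation should favour the first, the catalyst the second, and the absence of any amine (no dienamine) protects the third, while the bulky silyl ether keeps the C17 oxygen from competing for boron.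

Step 9
Reactants: 17 (R)-4-methoxy-2-methyl-4-oxobutanoic acid
Product: 18 methyl (R)-4-hydroxy-3-methylbutanoate
Conditions: BH3·SMe2, THF, 0 °C → rt; H2O
Reagents that add atoms: none
Why: Borane reduces a carboxylic acid much faster than an ester (chemoselective borane reduction), giving the C12 alcohol without touching C15 or the C13 stereocentre; the crude hydroxy ester is used at once to forestall lactonisation.

Step 10
Reactants: 18 methyl (R)-4-hydroxy-3-methylbutanoate
Product: 19 methyl (R)-4-iodo-3-methylbutanoate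
Conditions: I2, PPh3, imidazole, CH2Cl2, 0 °C → rt
Reagents that add atoms: iodine, [I][I]
Why: Appel-type iodination of a primary alcohol through the alkoxyphosphonium ion proceeds at C12 only, so the adjacent C13 stereocentre is not involved.

Step 11
Reactants: 19 methyl (R)-4-iodo-3-methylbutanoate
Product: 20 [(2R)-4-methoxy-2-methyl-4-oxobutyl]triphenylphosphonium iodide
Conditions: PPh3, MeCN, 80 °C
Reagents that add atoms: triphenylphosphine, c1ccc(cc1)P(c1ccccc1)c1ccccc1
Why: Quaternisation of PPh3 by the primary iodide (phosphonium salt formation by nucleophilic substitution) should outrun cyclisation of the γ-iodo ester at this temperature.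

Step 12
Reactants: 16 (1S,2S,4aS,8aS)-2-{[(tert-butyldimethylsilyl)oxy]methyl}-5,5,8a-trimethyl-1,2,4a,5,6,7,8,8a-octahydronaphthalene-1-carbaldehyde; 20 [(2R)-4-methoxy-2-methyl-4-oxobutyl]triphenylphosphonium iodide
Product: 22 methyl (11Z,13R)-17-[(tert-butyldimethylsilyl)oxy]labda-6,11-dien-15-oate, via phosphorus ylide 21 (not isolated)
Conditions: 20, NaN(SiMe3)2, THF, −78 → 0 °C; then 16, −78 °C → rt
Reagents that add atoms: none
Why: Wittig olefination with a non-stabilised, salt-free ylide forms the C11=C12 bond (mainly Z, geometry immaterial because the alkene is saturated in step 18); the equatorial C9 formyl group is the thermodynamically preferred epimer, so C9 should hold.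

Step 13
Reactants: 22 methyl (11Z,13R)-17-[(tert-butyldimethylsilyl)oxy]labda-6,11-dien-15-oate
Product: 23 (11Z,13R)-17-[(tert-butyldimethylsilyl)oxy]labda-6,11-dien-15-ol
Conditions: i-Bu2AlH (2.5 equiv), CH2Cl2, −78 → −20 °C; aq. KNaC4H4O6
Reagents that add atoms: none
Why: Ester reduction with i-Bu2AlH brings C15 to the alcohol level while the silyl ether and both alkenes are inert.

Step 14
Reactants: 23 (11Z,13R)-17-[(tert-butyldimethylsilyl)oxy]labda-6,11-dien-15-ol
Product: 24 (11Z,13R)-17-[(tert-butyldimethylsilyl)oxy]labda-6,11-dien-15-yl acetate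
Conditions: Ac2O, pyridine, DMAP (cat.), CH2Cl2, rt
Reagents that add atoms: acetic anhydride, CC(=O)OC(C)=O
Why: DMAP-catalysed acetylation of the only free hydroxyl installs the C15 acetate of the target early, since none of the remaining steps is strongly basic or nucleophilic.

Step 15
Reactants: 24 (11Z,13R)-17-[(tert-butyldimethylsilyl)oxy]labda-6,11-dien-15-yl acetate
Product: 25 (11Z,13R)-17-hydroxylabda-6,11-dien-15-yl acetate
Conditions: HF·pyridine, pyridine, THF, 0 °C → rt
Reagents that add atoms: none
Why: Fluoride-mediated desilylation under buffered, weakly acidic conditions frees C17–OH and leaves the acetate in place.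

Step 16
Reactants: 25 (11Z,13R)-17-hydroxylabda-6,11-dien-15-yl acetate
Product: 27 (11Z,13R)-17-oxolabda-7,11-dien-15-yl acetate, via β,γ-unsaturated aldehyde 26 (not isolated)
Conditions: Dess–Martin periodinane, CH2Cl2, 0 °C → rt; then DBU (excess), rt
Reagents that add atoms: none
Why: Dess–Martin oxidation gives the 6-en-17-al, whose doubly activated C8–H is removed by DBU and the dienolate reprotonated at C6 (base-mediated β,γ to α,β isomerisation), which erases C8 as intended while C9, lacking an acidifying group, is untouched.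

Step 17
Reactants: 27 (11Z,13R)-17-oxolabda-7,11-dien-15-yl acetate
Product: 28 (11Z,13R)-15-acetoxylabda-7,11-dien-17-oic acid
Conditions: NaClO2, NaH2PO4, 2-methylbut-2-ene, t-BuOH/H2O, rt
Reagents that add atoms: sodium chlorite, [Na+].[O-]Cl=O
Why: Pinnick oxidation converts the conjugated aldehyde to the acid without alkene migration, the scavenger intercepting hypochlorous acid before it can add to C11=C12.

Step 18
Reactants: 28 (11Z,13R)-15-acetoxylabda-7,11-dien-17-oic acid
Product: 29 (13S)-15-acetoxylabd-7-en-17-oic acid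
Conditions: 2-nitrobenzenesulfonohydrazide (excess, in portions), Et3N, CH2Cl2, rt
Reagents that add atoms: none
Why: Diimide reduction transfers H2 concertedly to the 1,2-disubstituted C11=C12 alkene far faster than to the trisubstituted, hindered C7=C8 bond and cannot isomerise either; the C13 descriptor changes from R to S only because C12 loses CIP priority.

**Compound list**

1 | isobutyronitrile | CC(C)C#N | starting material
2 | 5-iodopent-1-yne | C#CCCCI | starting material
3 | lithiated isobutyronitrile (N-lithio ketenimine form) | CC(C)=C=N[Li] | intermediate (not isolated)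
4 | 2,2-dimethylhept-6-ynenitrile | CC(C)(CCCC#C)C#N | intermediate
5 | N-(diisobutylalumanyl)-2,2-dimethylhept-6-yn-1-imine | CC(C)C[Al](CC(C)C)N=CC(C)(C)CCCC#C | intermediate (not isolated)
6 | 2,2-dimethylhept-6-ynal | O=CC(C)(C)CCCC#C | intermediate
7 | triethyl 4-phosphonocrotonate | CCOC(=O)/C=C/CP(=O)(OCC)OCC | starting material
8 | lithium salt of the C4 carbanion of triethyl 4-phosphonocrotonate | [Li+].CCOC(=O)/C=C/[CH-]P(=O)(OCC)OCC | intermediate (not isolated)
9 | ethyl (2E,4E)-6,6-dimethylundeca-2,4-dien-10-ynoate | CCOC(=O)/C=C/C=C/C(C)(C)CCCC#C | intermediate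
10 | (2E,4E)-6,6-dimethylundeca-2,4-dien-10-yn-1-ol | OC/C=C/C=C/C(C)(C)CCCC#C | intermediate
11 | tert-butyl{[(2E,4E)-6,6-dimethylundeca-2,4-dien-10-yn-1-yl]oxy}dimethylsilane | C#CCCCC(C)(C)/C=C/C=C/CO[Si](C)(C)C(C)(C)C | intermediate
12 | [(1E,7E,9E)-11-(tert-butyldimethylsilyloxy)-2,6,6-trimethylundeca-1,7,9-trien-1-yl]dimethylalane | C[Al](C)/C=C(\C)CCCC(C)(C)/C=C/C=C/CO[Si](C)(C)C(C)(C)C | intermediate (not isolated)
13 | lithium butyl[(1E,7E,9E)-11-(tert-butyldimethylsilyloxy)-2,6,6-trimethylundeca-1,7,9-trien-1-yl]dimethylalanate | [Li+].CCCC[Al-](C)(C)/C=C(\C)CCCC(C)(C)/C=C/C=C/CO[Si](C)(C)C(C)(C)C | intermediate (not isolated)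
14 | (2E,8E,10E)-12-[(tert-butyldimethylsilyl)oxy]-3,7,7-trimethyldodeca-2,8,10-trien-1-ol | OC/C=C(\C)CCCC(C)(C)/C=C/C=C/CO[Si](C)(C)C(C)(C)C | intermediate
15 | (2E,8E,10E)-12-[(tert-butyldimethylsilyl)oxy]-3,7,7-trimethyldodeca-2,8,10-trienal | O=C/C=C(\C)CCCC(C)(C)/C=C/C=C/CO[Si](C)(C)C(C)(C)C | intermediate
16 | (1S,2S,4aS,8aS)-2-{[(tert-butyldimethylsilyl)oxy]methyl}-5,5,8a-trimethyl-1,2,4a,5,6,7,8,8a-octahydronaphthalene-1-carbaldehyde (trans-fused; C11 formyl, C17 and C20 all β; H-5 α) | O=C[C@H]1[C@@H](CO[Si](C)(C)C(C)(C)C)C=C[C@H]2C(C)(C)CCC[C@]12C | intermediate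
17 | (R)-4-methoxy-2-methyl-4-oxobutanoic acid [(R)-2-methylsuccinic acid 4-methyl ester] | COC(=O)C[C@@H](C)C(=O)O | starting material
18 | methyl (R)-4-hydroxy-3-methylbutanoate | COC(=O)C[C@@H](C)CO | intermediate
19 | methyl (R)-4-iodo-3-methylbutanoate | COC(=O)C[C@@H](C)CI | intermediate
20 | [(2R)-4-methoxy-2-methyl-4-oxobutyl]triphenylphosphonium iodide | COC(=O)C[C@@H](C)C[P+](c1ccccc1)(c1ccccc1)c1ccccc1.[I-] | intermediate
21 | methyl (3R)-3-methyl-4-(triphenyl-λ5-phosphanylidene)butanoate | COC(=O)C[C@@H](C)C=P(c1ccccc1)(c1ccccc1)c1ccccc1 | intermediate (not isolated)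
22 | methyl (11Z,13R)-17-[(tert-butyldimethylsilyl)oxy]labda-6,11-dien-15-oate (H-5, H-8, H-9 α; C20 β) | COC(=O)C[C@@H](C)/C=C\[C@H]1[C@@H](CO[Si](C)(C)C(C)(C)C)C=C[C@H]2C(C)(C)CCC[C@]12C | intermediate
23 | (11Z,13R)-17-[(tert-butyldimethylsilyl)oxy]labda-6,11-dien-15-ol | OCC[C@@H](C)/C=C\[C@H]1[C@@H](CO[Si](C)(C)C(C)(C)C)C=C[C@H]2C(C)(C)CCC[C@]12C | intermediate
24 | (11Z,13R)-17-[(tert-butyldimethylsilyl)oxy]labda-6,11-dien-15-yl acetate | CC(=O)OCC[C@@H](C)/C=C\[C@H]1[C@@H](CO[Si](C)(C)C(C)(C)C)C=C[C@H]2C(C)(C)CCC[C@]12C | intermediate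
25 | (11Z,13R)-17-hydroxylabda-6,11-dien-15-yl acetate | CC(=O)OCC[C@@H](C)/C=C\[C@H]1[C@@H](CO)C=C[C@H]2C(C)(C)CCC[C@]12C | intermediate
26 | (11Z,13R)-17-oxolabda-6,11-dien-15-yl acetate | CC(=O)OCC[C@@H](C)/C=C\[C@H]1[C@@H](C=O)C=C[C@H]2C(C)(C)CCC[C@]12C | intermediate (not isolated)
27 | (11Z,13R)-17-oxolabda-7,11-dien-15-yl acetate | CC(=O)OCC[C@@H](C)/C=C\[C@H]1C(C=O)=CC[C@H]2C(C)(C)CCC[C@]12C | intermediate
28 | (11Z,13R)-15-acetoxylabda-7,11-dien-17-oic acid | CC(=O)OCC[C@@H](C)/C=C\[C@H]1C(C(=O)O)=CC[C@H]2C(C)(C)CCC[C@]12C | intermediate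
29 | (13S)-15-acetoxylabd-7-en-17-oic acid (CNP0412535.1) | CC(=O)OCC[C@@H](C)CC[C@H]1C(C(=O)O)=CC[C@H]2C(C)(C)CCC[C@]12C | target

**Step count and risks**

Total step count: 18. Longest linear sequence: 15 steps (steps 1–8, then 12–18); the side-chain branch is 3 steps (9–11).

Steps most likely to fail:

Step 8 (proposed new method). The β,β-disubstituted enal may be activated too weakly, so that cycloaddition is slow against ionisation of the dienyl silyl ether. The C10 methyl group, which must sit under the diene in the endo arrangement, may erode the trans-fusion selectivity. The catalyst may discriminate the enal faces poorly. The fallback replaces catalyst control by auxiliary control, a known class of reaction. Trienal 15 is oxidised (NaClO2, NaH2PO4, 2-methylbut-2-ene) to (2E,8E,10E)-12-[(tert-butyldimethylsilyl)oxy]-3,7,7-trimethyldodeca-2,8,10-trienoic acid F1. Pivaloyl chloride and Et3N convert this to the mixed pivalic anhydride F2, which acylates (S)-4-benzyloxazolidin-2-one in the presence of LiCl to give the N-trienoyl oxazolidinone F3. Me2AlCl (CH2Cl2, −30 °C) then promotes the intramolecular Diels–Alder reaction through the chelated s-cis imide, in which the diene adds to the face away from the benzyl group; the chelate model predicts the (5S,10S) series and the endo mode gives the trans-fused bicyclic imide F4. LiBH4 removes the auxiliary reductively to give [(1S,2S,4aS,8aS)-2-{[(tert-butyldimethylsilyl)oxy]methyl}-5,5,8a-trimethyl-1,2,4a,5,6,7,8,8a-octahydronaphthalen-1-yl]methanol F5, and Dess–Martin oxidation returns to the route at aldehyde 16.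

Step 12. Addition of the ylide to the hindered, α-branched C9 aldehyde may be slow, which would leave time for acylation of the ylide by the ester of a second ylide molecule and for base-induced epimerisation at C9. The fallback uses a chain fragment without an electrophilic site, so the ylide can be used in excess and warmed. Iodo ester 19 is reduced with i-Bu2AlH to (R)-4-iodo-3-methylbutan-1-ol F6 and silylated (Et3SiCl, imidazole) to triethyl{[(3R)-4-iodo-3-methylbutyl]oxy}silane F7. PPh3 converts this to [(2R)-2-methyl-4-(triethylsilyloxy)butyl]triphenylphosphonium iodide F8, and NaN(SiMe3)2 gives the corresponding ylide F9. Wittig reaction with 16 gives (11Z,13R)-17-[(tert-butyldimethylsilyl)oxy]-15-[(triethylsilyl)oxy]labda-6,11-diene F10. Selective cleavage of the triethylsilyl ether (pyridinium p-toluenesulfonate, MeOH, 0 °C) returns to the route at alcohol 23.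

Step 18. Diimide may decompose faster than it reduces the hindered Z-alkene, and forcing the reaction may bring partial reduction of the conjugated C7=C8 bond, which the carboxyl group activates toward diimide. The fallback removes that activation by a detour through the alcohol oxidation level. Enal 27 is reduced (NaBH4, CeCl3·7H2O, MeOH, 0 °C; Luche reduction) to (11Z,13R)-17-hydroxylabda-7,11-dien-15-yl acetate F11, whose trisubstituted, non-conjugated ring alkene is inert. The side-chain alkene is then saturated with a large excess of diimide or with H2 over RhCl(PPh3)3 to give (13S)-17-hydroxylabd-7-en-15-yl acetate F12. MnO2 gives (13S)-17-oxolabd-7-en-15-yl acetate F13, and Pinnick oxidation (NaClO2, NaH2PO4, 2-methylbut-2-ene) returns to the route at target 29.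

**Further compounds**

F1 | step 8 | (2E,8E,10E)-12-[(tert-butyldimethylsilyl)oxy]-3,7,7-trimethyldodeca-2,8,10-trienoic acid | OC(=O)/C=C(\C)CCCC(C)(C)/C=C/C=C/CO[Si](C)(C)C(C)(C)C
F2 | step 8 | (2E,8E,10E)-12-[(tert-butyldimethylsilyl)oxy]-3,7,7-trimethyldodeca-2,8,10-trienoic pivalic anhydride | CC(C)(C)C(=O)OC(=O)/C=C(\C)CCCC(C)(C)/C=C/C=C/CO[Si](C)(C)C(C)(C)C
F3 | step 8 | (S)-4-benzyl-3-[(2E,8E,10E)-12-[(tert-butyldimethylsilyl)oxy]-3,7,7-trimethyldodeca-2,8,10-trienoyl]oxazolidin-2-one | O=C(/C=C(\C)CCCC(C)(C)/C=C/C=C/CO[Si](C)(C)C(C)(C)C)N1[C@@H](Cc2ccccc2)COC1=O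
F4 | step 8 | (S)-4-benzyl-3-{[(1S,2S,4aS,8aS)-2-{[(tert-butyldimethylsilyl)oxy]methyl}-5,5,8a-trimethyl-1,2,4a,5,6,7,8,8a-octahydronaphthalen-1-yl]carbonyl}oxazolidin-2-one | O=C([C@H]1[C@@H](CO[Si](C)(C)C(C)(C)C)C=C[C@H]2C(C)(C)CCC[C@]12C)N1[C@@H](Cc2ccccc2)COC1=O
F5 | step 8 | [(1S,2S,4aS,8aS)-2-{[(tert-butyldimethylsilyl)oxy]methyl}-5,5,8a-trimethyl-1,2,4a,5,6,7,8,8a-octahydronaphthalen-1-yl]methanol | OC[C@H]1[C@@H](CO[Si](C)(C)C(C)(C)C)C=C[C@H]2C(C)(C)CCC[C@]12C
F6 | step 12 | (R)-4-iodo-3-methylbutan-1-ol | OCC[C@@H](C)CI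
F7 | step 12 | triethyl{[(3R)-4-iodo-3-methylbutyl]oxy}silane | CC[Si](CC)(CC)OCC[C@@H](C)CI
F8 | step 12 | [(2R)-2-methyl-4-(triethylsilyloxy)butyl]triphenylphosphonium iodide | CC[Si](CC)(CC)OCC[C@@H](C)C[P+](c1ccccc1)(c1ccccc1)c1ccccc1.[I-]
F9 | step 12 | triethyl{[(3R)-3-methyl-4-(triphenyl-λ5-phosphanylidene)butyl]oxy}silane | CC[Si](CC)(CC)OCC[C@@H](C)C=P(c1ccccc1)(c1ccccc1)c1ccccc1
F10 | step 12 | (11Z,13R)-17-[(tert-butyldimethylsilyl)oxy]-15-[(triethylsilyl)oxy]labda-6,11-diene | CC[Si](CC)(CC)OCC[C@@H](C)/C=C\[C@H]1[C@@H](CO[Si](C)(C)C(C)(C)C)C=C[C@H]2C(C)(C)CCC[C@]12C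
F11 | step 18 | (11Z,13R)-17-hydroxylabda-7,11-dien-15-yl acetate | CC(=O)OCC[C@@H](C)/C=C\[C@H]1C(CO)=CC[C@H]2C(C)(C)CCC[C@]12C
F12 | step 18 | (13S)-17-hydroxylabd-7-en-15-yl acetate | CC(=O)OCC[C@@H](C)CC[C@H]1C(CO)=CC[C@H]2C(C)(C)CCC[C@]12C
F13 | step 18 | (13S)-17-oxolabd-7-en-15-yl acetate | CC(=O)OCC[C@@H](C)CC[C@H]1C(C=O)=CC[C@H]2C(C)(C)CCC[C@]12C
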